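Temperature is what differs among the four new flasks, so from the two earlier runs I wanted the rise in temperature that multiplies the rate constant of D + Z to L by 10.

| flask | D | Z | temperature | remark | time |
|---|---|---|---|---|---|
| Thursday's | 0.010 M | 0.013 M | 66 °C | run made earlier |  |
| Sunday's | 0.010 M | 0.019 M | 91 °C | run made earlier |  |
| blue | 0.010 M | 0.0250 M | 55 °C |  | 10 min |
| green | 0.010 M | 0.0250 M | 100 °C |  | 10 min |
| amber | 0.010 M | 0.0250 M | 70 °C |  | 10 min |
| teal | 0.010 M | 0.0250 M | 85 °C |  | 10 min |

Thursday's run (percent of the D charged)

| time / min | L / % | D / % |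
|---|---|---|
| 0.417 | 0 | 96.7 |
| 0.667 | 1.1 | 98.0 |
| 0.833 | 0 | 97.6 |
| 1.33 | 4.3 | 91.9 |
| 2.00 | 5.5 | 92.7 |
| 3.00 | 6.2 | 88.4 |
| 5.00 | 10.8 | 80.9 |

Sunday's run (percent of the D charged)

| time / s | L / % | D / % |
|---|---|---|
| 10.0 | 2.5 | 94.8 |
| 15.0 | 4.1 | 91.2 |
| 25.0 | 5.2 | 86.2 |
| 30.0 | 8.5 | 84.1 |
| 50.0 | 13.9 | 75.0 |
| 80.0 | 20.1 | 64.9 |

(each reading ± 1 percentage point)

- the best flask by amount of L, in percent of the D charged; "all alike" if 1.5 percentage points covers them all (blue / green / amber / teal / all alike)
- amount of L at the end, in percent of the D charged, blue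
- amount of L at the end, in percent of the D charged, green
- amount of L at the end, in percent of the D charged, amber
- amount of L at the end, in percent of the D charged, teal

- a reading or a percentage of L counts all its forms, free or not
- a reading of D is of its free form alone

I read that constant in two ways from the last reading of each run, holding Z at its charge (the pseudo-first-order reckoning). The rise of L, divided by the mean of D, gave 1.84 /M/min for Thursday's run and 9.62 /M/min for Sunday's. The logarithmic fall of D gave 3.26 /M/min and 17.1 /M/min.

The two ways agreed on the ratio of hot to cold, 5.23 against 5.25, so I trusted the temperature dependence they share: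

width = temperature gap ÷ (powers of ten in that ratio) = 34.8 K

This is the decade width, the rise that multiplies the constant by 10.

But they parted on the size of the constant, the fall of D reading 1.77 times the rise of L. D fell by 1.77 and 1.75 per L read. Since D is read free and L with its held forms, I took the fall of D to be the cheat: some D sits held on L, gone from the reading without being converted. So I kept the constant from L, and let D be spent at 1.76 per L:

reach = constant × charge of Z × time

L = (1 − exp(−1.76 × reach)) ÷ 1.76

The decade width gave reaches of 0.222 for blue, 0.599 for amber, 1.62 for teal and 4.37 for green. L then came to 18.4%, 37.0%, 53.6% and 56.9%. Blue's reach stands below Sunday's 0.244, but that matches extent, not temperature: blue's 55 °C lies below 66 °C and 91 °C, so its constant is extrapolated and neither run tests it. Amber's lies beyond, and so do teal's and green's. I put green first, with less trust as the reach grew.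

The forecast, made apart from this, said green, with 16%, 75%, 36% and 58% for blue, green, amber and teal: “Nothing indicates L decays, so green is best.”

The flasks gave 17.5% in blue, 26.9% in green, 33.8% in amber and 39.5% in teal, so the best was teal.

    Z + L → Q (k = 0.0730 /M/s, Ea = 57.0 kJ/mol)
    Z → G (k = 2.70 × 10⁻⁶ /s, Ea = 113 kJ/mol)
    Z + Q → X (k = 0.0210 /M/s, Ea = 48.0 kJ/mol)
    D + L ⇌ J, settled at all times (K = 1400 /M, ΔH = −36.0 kJ/mol)
    D + Z → L (k = 0.0440 /M/s, Ea = 67.0 kJ/mol)
    (constants at 70 °C)

In blue, at 4.39 min, Z had a half-life of 93 min by forming L and 160 h by turning L into Q, and blue's L stood near my 18.4%. Green, at a reach of 4.37, ended with 26.9% L beside 39.1% Q and 13.5% X.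

At 80 °C, blue's neighbour has by the decade width a reach of 1.16 and L of 49.5%. It gave 40.0%, with 9.30% Q and 1.36% X.

(The data are simulated from invented constants; the scatter is artificial.)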